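**Retrosynthetic overview**
1. Target 12 ⇐ tribenzyl-protected ketone 11 by one global hydrogenolysis (benzyl ester, aryl benzyl ether, alkyl benzyl ether).
2. 11 ⇐ aryl–C(=O) bond: nickel-electrocatalytic reductive coupling of acyl thioester 10 (made in the flask from acid 7) with aryl bromide 9; the stereocentre sits next to the new bond and is not a reacting atom.
3. 7 ⇐ C(sp3)–OAr bond: Mitsunobu inversion of the (S)-hydroxy ester 3 with benzyl syringate 5, which gives the (R) centre.
4. 3 ⇐ O-benzyl-L-serine 1 (diazotisation with retention, then esterification); the only stereocentre is bought in 1.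
5. No ring is formed: both benzene rings are bought intact (syringic acid 4, 4-bromo-2,6-dimethoxyphenol 8).

Assumption: the stereodescriptor in the SMILES is read as (R) at C2 of the propanone chain, and 1, 4 and 8 are taken as catalogue compounds.

**Route**

Step 1
Reactants: 1 O-benzyl-L-serine
Product: 2 (S)-3-(benzyloxy)-2-hydroxypropanoic acid
Conditions: NaNO2, aq. H2SO4 (1 mol/L), 0 °C to rt
Reagents that add atoms: water (O)
Why: Diazotisation of an α-amino acid gives the α-hydroxy acid with net retention (double inversion through carboxylate participation), so the purchased (S) centre is kept.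

Step 2
Reactants: 2 (S)-3-(benzyloxy)-2-hydroxypropanoic acid
Product: 3 methyl (S)-3-(benzyloxy)-2-hydroxypropanoate
Conditions: MeOH, H2SO4 (cat.), 50 °C
Reagents that add atoms: methanol (CO)
Why: Fischer esterification does not touch the stereocentre and gives the activated α-hydroxy ester needed for the Mitsunobu step.

Step 3
Reactants: 4 syringic acid
Product: 5 benzyl 4-hydroxy-3,5-dimethoxybenzoate
Conditions: BnBr, KHCO3, DMF, 40 °C
Reagents that add atoms: benzyl bromide (BrCc1ccccc1)
Why: Hydrogencarbonate deprotonates only the carboxylic acid, so O-alkylation of the carboxylate gives the benzyl ester and leaves the phenol free.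

Step 4
Reactants: 3 methyl (S)-3-(benzyloxy)-2-hydroxypropanoate; 5 benzyl 4-hydroxy-3,5-dimethoxybenzoate
Product: 6 methyl (R)-3-(benzyloxy)-2-[4-(benzyloxycarbonyl)-2,6-dimethoxyphenoxy]propanoate
Conditions: PPh3, DIAD, toluene, 0 °C to rt
Reagents that add atoms: none
Why: Mitsunobu reaction: the acidic para-ester phenol displaces the oxyphosphonium of the α-hydroxy ester by SN2 with clean inversion, so the serine-derived (S) centre becomes the (R) aryl ether centre of the target.

Step 5
Reactants: 6 methyl (R)-3-(benzyloxy)-2-[4-(benzyloxycarbonyl)-2,6-dimethoxyphenoxy]propanoate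
Product: 7 (R)-3-(benzyloxy)-2-[4-(benzyloxycarbonyl)-2,6-dimethoxyphenoxy]propanoic acid
Conditions: LiOH (1.1 equiv), THF/H2O 3:1, 0 °C; then aq. HCl to pH 3
Reagents that add atoms: lithium hydroxide ([Li+].[OH-])
Why: Saponification of the unhindered aliphatic methyl ester is much faster at 0 °C than attack on the electron-rich benzyl benzoate or α-deprotonation, so the acid forms without epimerisation.

Step 6
Reactants: 8 4-bromo-2,6-dimethoxyphenol
Product: 9 2-(benzyloxy)-5-bromo-1,3-dimethoxybenzene
Conditions: BnBr, K2CO3, acetone, reflux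
Reagents that add atoms: benzyl bromide (BrCc1ccccc1)
Why: Williamson ether synthesis protects the phenol so that it can neither be acylated nor act as a proton source in the coupling.

Step 7
Reactants: 7 (R)-3-(benzyloxy)-2-[4-(benzyloxycarbonyl)-2,6-dimethoxyphenoxy]propanoic acid; 9 2-(benzyloxy)-5-bromo-1,3-dimethoxybenzene
Product: 11 benzyl 4-{[(2R)-3-(benzyloxy)-1-[4-(benzyloxy)-3,5-dimethoxyphenyl]-1-oxopropan-2-yl]oxy}-3,5-dimethoxybenzoate, via S-2-pyridyl thioester 10 (not isolated)
Conditions: 2-mercaptopyridine, DCC, DMA, 0 °C to rt, filter; then 9 (1.5 equiv), NiBr2(dme) (10 mol%), 4,4'-di-tert-butyl-2,2'-bipyridine (12 mol%), nBu4NBr, DMA, undivided cell, Zn anode, Ni-foam cathode, constant current 4 mA, 2.3 F/mol, rt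
Reagents that add atoms: none
Why: Proposed new method: nickel-electrocatalytic reductive acyl–aryl cross-electrophile coupling of an S-2-pyridyl thioester bearing an α-stereocentre – cathodically formed zerovalent nickel (bipyridine-ligated) inserts into the C–Br bond of 9, the aryl divalent nickel is reduced to aryl monovalent nickel, and this adds the N,S-chelating acyl–S bond of 10 to give an acyl(aryl) trivalent nickel that reductively eliminates the ketone faster than it loses CO; the C(acyl)–C(aryl) bond therefore forms with no free acyl radical (no decarbonylation to an α-aryloxyalkyl radical), no base and no organometallic nucleophile, the (R) centre is never a reacting atom, and divalent zinc from the anode binds the pyridinethiolate; closest known reaction type: nickel-catalysed reductive ketone synthesis from S-2-pyridyl thioesters and alkyl halides with zinc or manganese powder, together with nickel/bipyridine electroreductive cross-electrophile coupling of aryl bromides.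

Step 8
Reactants: 11 benzyl 4-{[(2R)-3-(benzyloxy)-1-[4-(benzyloxy)-3,5-dimethoxyphenyl]-1-oxopropan-2-yl]oxy}-3,5-dimethoxybenzoate
Product: 12 4-{[(2R)-3-hydroxy-1-(4-hydroxy-3,5-dimethoxyphenyl)-1-oxopropan-2-yl]oxy}-3,5-dimethoxybenzoic acid
Conditions: H2 (1 atm), 10% Pd/C, EtOAc/EtOH, rt
Reagents that add atoms: none
Why: Neutral catalytic hydrogenolysis removes all three benzyl groups in one operation without acid or base, so the enolisable α-aryloxy ketone centre is not epimerised; 11 is chromatographed first to remove sulfur traces.

**Compound list**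
1 | O-benzyl-L-serine, (S)-2-amino-3-(benzyloxy)propanoic acid | N[C@@H](COCc1ccccc1)C(=O)O | starting material
2 | (S)-3-(benzyloxy)-2-hydroxypropanoic acid | O[C@@H](COCc1ccccc1)C(=O)O | intermediate
3 | methyl (S)-3-(benzyloxy)-2-hydroxypropanoate | O[C@@H](COCc1ccccc1)C(=O)OC | intermediate
4 | syringic acid, 4-hydroxy-3,5-dimethoxybenzoic acid | COc1cc(cc(OC)c1O)C(=O)O | starting material
5 | benzyl 4-hydroxy-3,5-dimethoxybenzoate | COc1cc(cc(OC)c1O)C(=O)OCc1ccccc1 | intermediate
6 | methyl (R)-3-(benzyloxy)-2-[4-(benzyloxycarbonyl)-2,6-dimethoxyphenoxy]propanoate | COC(=O)[C@@H](COCc1ccccc1)Oc1c(OC)cc(cc1OC)C(=O)OCc1ccccc1 | intermediate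
7 | (R)-3-(benzyloxy)-2-[4-(benzyloxycarbonyl)-2,6-dimethoxyphenoxy]propanoic acid | OC(=O)[C@@H](COCc1ccccc1)Oc1c(OC)cc(cc1OC)C(=O)OCc1ccccc1 | intermediate
8 | 4-bromo-2,6-dimethoxyphenol | COc1cc(Br)cc(OC)c1O | starting material
9 | 2-(benzyloxy)-5-bromo-1,3-dimethoxybenzene | COc1cc(Br)cc(OC)c1OCc1ccccc1 | intermediate
10 | S-(pyridin-2-yl) (R)-3-(benzyloxy)-2-[4-(benzyloxycarbonyl)-2,6-dimethoxyphenoxy]propanethioate (formed in the flask, not isolated) | O=C(Sc1ccccn1)[C@@H](COCc1ccccc1)Oc1c(OC)cc(cc1OC)C(=O)OCc1ccccc1 | intermediate
11 | benzyl 4-{[(2R)-3-(benzyloxy)-1-[4-(benzyloxy)-3,5-dimethoxyphenyl]-1-oxopropan-2-yl]oxy}-3,5-dimethoxybenzoate | COc1cc(cc(OC)c1OCc1ccccc1)C(=O)[C@@H](COCc1ccccc1)Oc1c(OC)cc(cc1OC)C(=O)OCc1ccccc1 | intermediate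
12 | 4-{[(2R)-3-hydroxy-1-(4-hydroxy-3,5-dimethoxyphenyl)-1-oxopropan-2-yl]oxy}-3,5-dimethoxybenzoic acid | COc1cc(C(=O)[C@@H](CO)Oc2c(OC)cc(C(=O)O)cc2OC)cc(OC)c1O | target

**Step count and risks**
Total steps: 8. Longest linear sequence: 6 (steps 1, 2, 4, 5, 7, 8); steps 3 and 6 are one-step side branches.

Step 7 (the proposed new coupling) is the most likely to fail. The risks are biaryl or aryl thioether formation in place of the ketone, CO loss from the acyl nickel species, and cathodic cleavage of the α-aryloxy ketone if the charge is overrun. The fallback uses known chemistry and sets out from 7 and 9. Acid 7 is converted into thioester 10 as in the first stage of step 7, and 10 is isolated by filtration, evaporation and a short silica plug. Bromide 9 is treated with Mg turnings and LiCl in THF to give [4-(benzyloxy)-3,5-dimethoxyphenyl]magnesium bromide F1. F1 (1.1 equiv) is added to 10 in THF at −78 °C and the mixture is quenched cold with aq. NH4Cl (Mukaiyama ketone synthesis). The N,S-chelated magnesium adduct does not collapse before work-up, so there is no over-addition and no enolisation, and the benzyl benzoate is much less electrophilic than the thioester. This fallback comes back to the route at 11.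

Step 4 (Mitsunobu with a phenol flanked by two methoxy groups) may be slow or give hydrazide alkylation. The fallback sets out from 3 and 5. Alcohol 3 is treated with Tf2O and 2,6-lutidine in CH2Cl2 at −78 °C to give methyl (S)-3-(benzyloxy)-2-{[(trifluoromethyl)sulfonyl]oxy}propanoate F2. F2 is displaced with inversion by the potassium phenoxide of 5 (K2CO3, MeCN, −20 °C to rt). This fallback comes back to the route at 6.

Step 8 (hydrogenolysis) may reduce the aryl ketone or cleave the α-aryloxy C–O bond before the slow alkyl benzyl ether has gone. The fallback sets out from 11 and uses non-reductive Lewis-acid debenzylation: BCl3 and pentamethylbenzene as benzyl-cation scavenger in CH2Cl2 at −78 °C, then a MeOH quench. The methyl ethers survive at this temperature. No new compound is made on this way (F0), and it comes back to the route at 12.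

**Further compounds**
F1 | step 7 | [4-(benzyloxy)-3,5-dimethoxyphenyl]magnesium bromide | COc1cc([Mg]Br)cc(OC)c1OCc1ccccc1
F2 | step 4 | methyl (S)-3-(benzyloxy)-2-{[(trifluoromethyl)sulfonyl]oxy}propanoate | COC(=O)[C@H](COCc1ccccc1)OS(=O)(=O)C(F)(F)F
F0 | step 8 | none | none
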